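**Retrosynthetic overview**

1. The C8 2-methylbutanoate is put on last by selective acylation of a C8/C9 diol; that diol comes from osmylation of C8=C9 anti to the C7 angelate, and the C7 carbinol from CBS reduction of a C7 enone whose only enolisable carbon, C6, is gem-dimethylated.
2. The seven-membered ring (formed last) is disconnected by RCM between a C10 vinyl and a C5 butenyl group, followed by allylic oxidation at C7; the C3 methyl enters late by cuprate addition and Saegusa–Ito oxidation, the silyl enol ether masking C1=O during the C7 reduction.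
3. Key disconnection C5–C11 (cyclobutane, formed second, on the six-membered ring that is present from the start): one-pot copper-catalysed 1,4-addition of methyl to C10 of a monocyclic 3-vinyl-4-(1-bromopent-4-enyl)cyclohexenone and 4-exo-tet alkylation of the resulting enolate at C5.
4. Enabling feature: in ring A the C1 carbonyl makes C10 a β-acceptor carbon and C11 the enolate carbon generated there, while C5 hangs on C4, 1,3 to C11 across C10, so that one enolate alkylation closes the cyclobutane C4–C5–C11–C10; the enolate oxygen cannot reach C5 without creating a bridgehead enol ether.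
5. The monocyclic precursor comes in three steps from 1,4-dioxaspiro[4.5]decan-7-one and pent-4-enal (proline aldol, vinyl Grignard addition with acid work-up, Appel inversion).

Key step: step 4

Remark: names and text use longipinane numbering (C1 ketone, C2=C3 with C15 on C3, C4 and C11 bridgeheads, C5 and C10 the other two cyclobutane carbons, C6 the CMe2 carbon, C7–C9 the oxygenated carbons); 1, 2, 17 and 20 are assumed to be commercial.

**Route**

Step 1
Reactants: 1 1,4-dioxaspiro[4.5]decan-7-one; 2 pent-4-enal
Product: 3 (8S)-8-[(1S)-1-hydroxypent-4-en-1-yl]-1,4-dioxaspiro[4.5]decan-7-one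
Conditions: L-proline (30 mol%), DMSO, 4 °C, 1 in excess, slow addition of 2
Reagents that add atoms: none
Why: Proline-catalysed direct aldol reaction (enamine catalysis): the enamine should form on the C8 side, away from the spiro-ketal, and add to the aldehyde through the usual hydrogen-bonded chair-like transition state, which sets both new stereocentres (anti, 8S and 1′S) under catalyst control.

Step 2
Reactants: 3
Product: 5 (4R)-3-ethenyl-4-[(1S)-1-hydroxypent-4-en-1-yl]cyclohex-2-en-1-one, via ketal diol 4 (not isolated)
Conditions: CH2=CHMgBr (3 equiv), THF, −78 → 0 °C; then 1 M HCl, THF, 0 °C → rt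
Reagents that add atoms: vinylmagnesium bromide, C=C[Mg]Br; water, O
Why: Grignard 1,2-addition to the ketone, then acid-induced ketal hydrolysis and dehydration of the tertiary β-hydroxy ketone (the β-keto-ketal variant of the Stork–Danheiser enone synthesis) should give the 3-vinyl enone; the two existing stereocentres are not touched and the new carbinol centre is lost again.

Step 3
Reactants: 5
Product: 6 (4R)-4-[(1R)-1-bromopent-4-en-1-yl]-3-ethenylcyclohex-2-en-1-one
Conditions: CBr4, PPh3, CH2Cl2, 0 °C
Reagents that add atoms: carbon tetrabromide, BrC(Br)(Br)Br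
Why: Appel reaction: bromide displaces the alkoxyphosphonium group in an SN2 step, so the carbinol centre is inverted to the (R)-bromide that the ring closure needs.

Step 4
Reactants: 6
Product: 8 (1R,5S,6R,7S)-7-(but-3-en-1-yl)-6-ethenyl-6-methylbicyclo[3.1.1]heptan-2-one, via magnesium enolate 7 (not isolated)
Conditions: MeMgBr (1.3 equiv), Cu(OTf)2 (5 mol%), 1,3-dimesitylimidazolinium chloride (6 mol%), Et2O, −30 °C; then THF–DMPU, 0 → 40 °C
Reagents that add atoms: methylmagnesium bromide, C[Mg]Br
Why: A methylcopper–NHC species formed from MeMgBr adds its methyl group to C10 of the dienone in the 1,4-sense and leaves bromomagnesium enolate 7, whose only nucleophilic carbon is C11; on warming in the polar medium this enolate displaces the secondary bromide at C5 by intramolecular SN2 alkylation and so forms the C5–C11 bond. The closest known reaction types are the copper–NHC-catalysed 1,4-addition of Grignard reagents to 3-alkenylcyclohexenones that builds alkenyl-bearing quaternary centres, conjugate-addition-initiated ring closure of halo enones, and the base-induced keto halide or keto sulfonate cyclisation that gives bicyclo[3.1.1]heptan-2-ones. The cyclobutane closes in the 4-exo-tet mode, and the same bond completes the second six-membered ring of the bicyclo[3.1.1]heptanone. C10 is controlled by C4 (allylic 1,2-strain with the vinyl group holds the C4 side chain pseudo-axial and the methyl group enters axially on the opposite face), C11 can only bond on the ring face that carries the side chain, and C5 results from inversion of the (R)-bromide, which turns the butenyl chain away from the carbonyl bridge. The step needs 1,4- instead of 1,6-addition, C- instead of O-alkylation and substitution instead of elimination: the first should be secured by the NHC–copper/Grignard system, the second by the substrate, because O-alkylation would place a C=C bond at the bridgehead of a 2-oxabicyclo[2.2.2]octene, and the third by the trans-diaxial arrangement of methyl group and side chain, which holds the C–Br bond anti to C11.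

Step 5
Reactants: 8
Product: 9 (1R,5S,6R,7S)-7-(but-3-en-1-yl)-6-ethenyl-6-methylbicyclo[3.1.1]hept-3-en-2-one
Conditions: IBX (2.5 equiv), DMSO, 70 °C
Reagents that add atoms: none
Why: IBX dehydrogenation of a ketone to its enone; it can only run towards C2–C3 because the other α-carbon (C11) is a bridgehead that cannot enolise, and no stereocentre is formed.

Step 6
Reactants: 9
Product: 10 (4S,5S,10R,11R)-12,13,15-trinorlongipina-2,8-dien-1-one
Conditions: second-generation Grubbs catalyst (H2IMes)(PCy3)Cl2Ru=CHPh (5 mol%), CH2Cl2, 40 °C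
Reagents that add atoms: none
Why: Ring-closing metathesis: the vinyl group on C10 and the butenyl chain on C5 both sit on the cyclobutane face away from the enone bridge, so the cis-cycloheptene should close readily; no stereocentre is formed.

Step 7
Reactants: 10
Product: 11 (4S,5S,10R,11R)-12,13,15-trinorlongipina-2,8-diene-1,7-dione
Conditions: Rh2(cap)4 (dirhodium tetrakis(caprolactamate), 1 mol%), t-BuOOH (5 equiv), K2CO3, CH2Cl2, rt
Reagents that add atoms: tert-butyl hydroperoxide, CC(C)(C)OO
Why: Dirhodium-catalysed allylic oxidation with t-BuOOH turns an allylic CH2 into an enone carbonyl; C7 is the only allylic methylene of the C8=C9 bond (C10 is quaternary) and the bridgehead γ-hydrogen of the other enone is not activated; no stereocentre is formed.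

Step 8
Reactants: 11
Product: 13 (4S,5S,10R,11R)-15-norlongipina-2,8-diene-1,7-dione, via monomethyl ketone 12 (not isolated)
Conditions: LiN(SiMe3)2 (1.1 equiv), THF, −78 °C, MeI; then LiN(SiMe3)2 (1.2 equiv), MeI, −78 → 0 °C
Reagents that add atoms: iodomethane, CI
Why: Twofold α-alkylation of the cross-conjugated lithium enolate: C6 carries the only acidic hydrogens of the molecule (both enones end in bridgehead or quaternary carbons), so exhaustive methylation should give the gem-dimethyl group and leaves no new stereocentre.

Step 9
Reactants: 13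
Product: 14 (3S,4S,5S,10R,11R)-1-(triethylsilyloxy)longipina-1,8-dien-7-one
Conditions: Me2CuLi (1.5 equiv), Et3SiCl (3 equiv), THF, −78 °C; Et3N, aq. NaHCO3
Reagents that add atoms: lithium dimethylcuprate, C[Cu-]C.[Li+]; chlorotriethylsilane, CC[Si](CC)(CC)Cl
Why: Cuprate conjugate addition with in situ silylation: the unhindered β-carbon C3 of the bicyclic enone should react while the second enone, with a neopentylic β-carbon C9 and a carbonyl flanked by the quaternary C6, stays untouched; the methyl group enters from the face of the C5 bridge, a stereocentre that step 11 removes again.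

Step 10
Reactants: 14
Product: 15 (3S,4S,5S,7R,10R,11R)-1-(triethylsilyloxy)longipina-1,8-dien-7-ol
Conditions: (S)-Me-CBS oxazaborolidine (0.5 equiv), catecholborane (2 equiv), toluene, −78 °C
Reagents that add atoms: none
Why: Corey–Bakshi–Shibata reduction of the only remaining ketone (ring A is masked as its silyl enol ether): with the quaternary C6 as the large and the vinylic C8 as the small substituent the catalyst should deliver hydride to give the (7R)-carbinol under reagent control.

Step 11
Reactants: 15
Product: 16 (4R,5S,7R,10R,11R)-7-hydroxylongipina-2,8-dien-1-one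
Conditions: Pd(OAc)2 (1.1 equiv), MeCN, rt
Reagents that add atoms: none
Why: Saegusa–Ito oxidation: the palladium enolate formed from the silyl enol ether loses the C3 hydrogen by β-hydride elimination, which restores the C1 ketone as the 3-methyl enone and erases the C3 stereocentre.

Step 12
Reactants: 16; 17 angelic anhydride
Product: 18 (4R,5S,7R,10R,11R)-1-oxolongipina-2,8-dien-7-yl (2Z)-2-methylbut-2-enoate
Conditions: LiN(SiMe3)2 (1.05 equiv), THF, −78 °C; 17, −78 → 0 °C; aq. NH4Cl
Reagents that add atoms: none
Why: O-acylation of the lithium alkoxide with the anhydride (the base takes the hydroxyl proton, far more acidic than the γ-methyl of the enone); without a nucleophilic catalyst the Z geometry of the angelate should be kept, and no stereocentre is touched.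

Step 13
Reactants: 18
Product: 19 (4R,5S,7S,8S,9S,10R,11R)-8,9-dihydroxy-1-oxolongipin-2-en-7-yl (2Z)-2-methylbut-2-enoate
Conditions: OsO4 (5 mol%), NMO (1.5 equiv), acetone–H2O, 0 °C → rt
Reagents that add atoms: osmium tetroxide, O=[Os](=O)(=O)=O; N-methylmorpholine N-oxide, C[N+]1([O-])CCOCC1; water, O
Why: Catalytic osmium tetroxide syn-dihydroxylation: the non-conjugated cis C8=C9 bond should react ahead of the two conjugated trisubstituted C=C bonds, and osmylation anti to the allylic C7 acyloxy group places the two new hydroxyls cis to each other and trans to the C7 oxygen (8S, 9S).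

Step 14
Reactants: 19; 20 (R)-2-methylbutanoic acid
Product: 21 (4R,5S,7S,8S,9S,10R,11R)-9-hydroxy-8-[(2R)-2-methylbutanoyloxy]-1-oxolongipin-2-en-7-yl (2Z)-2-methylbut-2-enoate (CNP0206166.1)
Conditions: DCC (1.3 equiv), DMAP (0.1 equiv), CH2Cl2, −20 → 0 °C
Reagents that add atoms: none
Why: Steglich esterification: of the two hydroxyls C8–OH is the less hindered one (C9–OH is neopentylic next to the quaternary C10), so monoacylation should occur at C8; the acyl stereocentre comes in with 20 and no ring stereocentre is affected.

**Compound list**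

1 | 1,4-dioxaspiro[4.5]decan-7-one | O=C1CCCC2(C1)OCCO2 | starting material
2 | pent-4-enal | C=CCCC=O | starting material
3 | (8S)-8-[(1S)-1-hydroxypent-4-en-1-yl]-1,4-dioxaspiro[4.5]decan-7-one | C=CCC[C@H](O)[C@@H]1CCC2(CC1=O)OCCO2 | intermediate
4 | (8S)-7-ethenyl-8-[(1S)-1-hydroxypent-4-en-1-yl]-1,4-dioxaspiro[4.5]decan-7-ol (ketal diol, C7 epimers) | C=CCC[C@H](O)[C@@H]1CCC2(CC1(O)C=C)OCCO2 | intermediate
5 | (4R)-3-ethenyl-4-[(1S)-1-hydroxypent-4-en-1-yl]cyclohex-2-en-1-one | C=CCC[C@H](O)[C@@H]1CCC(=O)C=C1C=C | intermediate
6 | (4R)-4-[(1R)-1-bromopent-4-en-1-yl]-3-ethenylcyclohex-2-en-1-one | C=CCC[C@@H](Br)[C@@H]1CCC(=O)C=C1C=C | intermediate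
7 | bromomagnesium enolate of 4-[(1R)-1-bromopent-4-en-1-yl]-3-ethenyl-3-methylcyclohexanone (3-methyl trans to the C4 side chain) | C=CCC[C@@H](Br)[C@@H]1CCC(O[Mg]Br)=C[C@]1(C)C=C | intermediate
8 | (1R,5S,6R,7S)-7-(but-3-en-1-yl)-6-ethenyl-6-methylbicyclo[3.1.1]heptan-2-one | C=CCC[C@H]1[C@@H]2CCC(=O)[C@H]1[C@]2(C)C=C | intermediate
9 | (1R,5S,6R,7S)-7-(but-3-en-1-yl)-6-ethenyl-6-methylbicyclo[3.1.1]hept-3-en-2-one | C=CCC[C@H]1[C@@H]2C=CC(=O)[C@H]1[C@]2(C)C=C | intermediate
10 | (4S,5S,10R,11R)-12,13,15-trinorlongipina-2,8-dien-1-one | O=C1C=C[C@H]2[C@@H]3CCC=C[C@@]2(C)[C@H]13 | intermediate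
11 | (4S,5S,10R,11R)-12,13,15-trinorlongipina-2,8-diene-1,7-dione | O=C1C=C[C@H]2[C@@H]3CC(=O)C=C[C@@]2(C)[C@H]13 | intermediate
12 | 13,15-dinorlongipina-2,8-diene-1,7-dione (6-monomethyl ketone, ring stereocentres as in 11, C6 epimers) | O=C1C=C[C@H]2[C@@H]3C(C)C(=O)C=C[C@@]2(C)[C@H]13 | intermediate
13 | (4S,5S,10R,11R)-15-norlongipina-2,8-diene-1,7-dione | O=C1C=C[C@H]2[C@@H]3C(C)(C)C(=O)C=C[C@@]2(C)[C@H]13 | intermediate
14 | (3S,4S,5S,10R,11R)-1-(triethylsilyloxy)longipina-1,8-dien-7-one | CC[Si](CC)(CC)OC1=C[C@@H](C)[C@H]2[C@@H]3C(C)(C)C(=O)C=C[C@@]2(C)[C@H]13 | intermediate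
15 | (3S,4S,5S,7R,10R,11R)-1-(triethylsilyloxy)longipina-1,8-dien-7-ol | CC[Si](CC)(CC)OC1=C[C@@H](C)[C@H]2[C@@H]3C(C)(C)[C@H](O)C=C[C@@]2(C)[C@H]13 | intermediate
16 | (4R,5S,7R,10R,11R)-7-hydroxylongipina-2,8-dien-1-one | O=C1C=C(C)[C@H]2[C@@H]3C(C)(C)[C@H](O)C=C[C@@]2(C)[C@H]13 | intermediate
17 | angelic anhydride, (2Z)-2-methylbut-2-enoic anhydride | C/C=C(/C)C(=O)OC(=O)/C(C)=C\C | starting material
18 | (4R,5S,7R,10R,11R)-1-oxolongipina-2,8-dien-7-yl (2Z)-2-methylbut-2-enoate | O=C1C=C(C)[C@H]2[C@@H]3C(C)(C)[C@H](OC(=O)/C(C)=C\C)C=C[C@@]2(C)[C@H]13 | intermediate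
19 | (4R,5S,7S,8S,9S,10R,11R)-8,9-dihydroxy-1-oxolongipin-2-en-7-yl (2Z)-2-methylbut-2-enoate | O=C1C=C(C)[C@H]2[C@@H]3C(C)(C)[C@H](OC(=O)/C(C)=C\C)[C@@H](O)[C@@H](O)[C@@]2(C)[C@H]13 | intermediate
20 | (R)-2-methylbutanoic acid | CC[C@@H](C)C(=O)O | starting material
21 | (4R,5S,7S,8S,9S,10R,11R)-9-hydroxy-8-[(2R)-2-methylbutanoyloxy]-1-oxolongipin-2-en-7-yl (2Z)-2-methylbut-2-enoate (CNP0206166.1) | C/C=C(/C)C(=O)O[C@@H]1[C@@H](OC(=O)[C@H](C)CC)[C@@H](O)[C@@]2(C)[C@@H]3C(=O)C=C(C)[C@H]2[C@@H]3C1(C)C | target

**Step count and risks**

Total step count: 14. Longest linear sequence: 14 steps (from 1).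

Steps most likely to fail:

Step 4. The methyl group may be transferred to the terminal carbon of the vinyl group (1,6-addition) instead of C10, and the magnesium enolate may close the four-membered ring too slowly, so that loss of HBr or simple protonation takes over. The fallback changes the order of ring formation and separates the two events. Setting out from 6, ring-closing metathesis (second-generation Grubbs catalyst, CH2Cl2) closes the seven-membered ring first and gives (4aR,5R)-5-bromo-3,4,4a,5,6,7-hexahydro-2H-benzo[7]annulen-2-one F1. Copper–NHC-catalysed 1,4-addition of MeMgBr in the presence of Me3SiCl then gives the cis-fused trimethylsilyl enol ether F2, which can be purified. MeLi in THF–HMPA releases the lithium enolate, which closes the cyclobutane transannularly (keto halide cyclisation in a cis-fused bicycle, where the ring holds the bromide next to C11) to the tricyclic ketone F3. IBX dehydrogenation of F3 gives 10, where the route is rejoined.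

Step 1. The unbranched aldehyde may self-condense, the enamine may form towards the ketal carbon and eliminate a ketal oxygen, or the enantioselectivity may be insufficient. The fallback is an auxiliary-controlled aldol addition. Setting out from 1, condensation with (S)-1-amino-2-(methoxymethyl)pyrrolidine gives the SAMP hydrazone F4. Deprotonation with LiN(i-Pr)2 on the unhindered side and addition of 2 at low temperature gives the β-hydroxy hydrazone F5. Two-phase hydrolysis with aqueous oxalic acid releases the auxiliary and returns to 3.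

Step 13. Osmylation of the angelate double bond may compete with that of the hindered ring alkene, or the facial selectivity may be poor. In the fallback the diol is made before the angelate is present and is then protected. Setting out from 16, OsO4 (cat.)/NMO gives the 7,8,9-triol F6 (attack anti to the free allylic hydroxyl). 2,2-Dimethoxypropane/PPTS protects the cis C8/C9 diol as the acetonide F7. LiN(SiMe3)2 and 17 esterify C7–OH to the angelate acetonide F8. Aqueous acetic acid removes the acetonide and returns to 19.

Further compounds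
F1 | step 4 | (4aR,5R)-5-bromo-3,4,4a,5,6,7-hexahydro-2H-benzo[7]annulen-2-one | O=C1C=C2C=CCC[C@@H](Br)[C@@H]2CC1
F2 | step 4 | {[(4aR,5R,9aS)-5-bromo-9a-methyl-4,4a,5,6,7,9a-hexahydro-3H-benzo[7]annulen-2-yl]oxy}trimethylsilane | C[Si](C)(C)OC1=C[C@]2(C)C=CCC[C@@H](Br)[C@@H]2CC1
F3 | step 4 | (4S,5S,10R,11R)-12,13,15-trinorlongipin-8-en-1-one | O=C1CC[C@H]2[C@@H]3CCC=C[C@@]2(C)[C@H]13
F4 | step 1 | SAMP hydrazone of 1,4-dioxaspiro[4.5]decan-7-one (C=N geometry not fixed) | COC[C@@H]1CCCN1N=C1CCCC2(C1)OCCO2
F5 | step 1 | SAMP hydrazone of (8S)-8-[(1S)-1-hydroxypent-4-en-1-yl]-1,4-dioxaspiro[4.5]decan-7-one | C=CCC[C@H](O)[C@@H]1CCC2(CC1=NN1CCC[C@H]1COC)OCCO2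
F6 | step 13 | (4R,5S,7S,8R,9S,10R,11R)-7,8,9-trihydroxylongipin-2-en-1-one | O=C1C=C(C)[C@H]2[C@@H]3C(C)(C)[C@H](O)[C@@H](O)[C@@H](O)[C@@]2(C)[C@H]13
F7 | step 13 | 8,9-O-isopropylidene derivative of the 7,8,9-triol (free C7–OH) | O=C1C=C(C)[C@H]2[C@@H]3C(C)(C)[C@H](O)[C@H]4OC(C)(C)O[C@H]4[C@@]2(C)[C@H]13
F8 | step 13 | 8,9-O-isopropylidene derivative of the 7-angelate | O=C1C=C(C)[C@H]2[C@@H]3C(C)(C)[C@H](OC(=O)/C(C)=C\C)[C@H]4OC(C)(C)O[C@H]4[C@@]2(C)[C@H]13
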